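The disconnection is the C3–C4 bond of the heptan-3-one chain, between the ketone carbon and the α-methylene on the catechol side. The feature exploited is that the chain C1–C7 linking the syringyl ring (at C1) and the catechol ring (at C7) is unbranched and free of stereocentres. C4 may therefore enter as an acetylide carbon, and C1=C2 and C6=C7 as styrenyl alkenes made from two benzaldehydes. The key step adds a lithium enynide (C4–C7) to a cinnamoyl Weinreb amide (C1–C3), giving a tri-O-benzyl 1,6-dien-4-yn-3-one. One hydrogenation then saturates the chain and frees the three phenols.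

Key step: step 3

Remark on the chemistry: the target has no stereocentre and no stereogenic double bond, so it is achiral; the compound as drawn is the only stereoisomer and no step has to set configuration.

Step 1
Reactants: 1 4-(benzyloxy)-3,5-dimethoxybenzaldehyde; 2 diethyl {2-[methoxy(methyl)amino]-2-oxoethyl}phosphonate
Product: 4 (2E)-3-[4-(benzyloxy)-3,5-dimethoxyphenyl]-N-methoxy-N-methylprop-2-enamide, via sodium phosphonate carbanion 3 (not isolated)
Conditions: NaH, THF, 0 °C; then 1, 0 °C → rt
Reagents that add atoms: none
Why: Horner–Wadsworth–Emmons olefination of a non-enolisable aromatic aldehyde with a stabilised phosphonoacetamide carbanion should give the E-cinnamoyl Weinreb amide, installing C2 and C3 at the acyl oxidation level in one operation.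

Step 2
Reactants: 5 3,4-bis(benzyloxy)benzaldehyde; 6 [3-(trimethylsilyl)prop-2-yn-1-yl]triphenylphosphonium bromide
Product: 9 4-[3,4-bis(benzyloxy)phenyl]but-3-en-1-yne (E/Z mixture), via phosphonium ylide 7 (not isolated), via TMS-enyne 8 (not isolated)
Conditions: n-BuLi, THF, −78 °C; then 5, −78 °C → rt; then MeOH, K2CO3 (cat.), rt, same pot
Reagents that add atoms: none
Why: Wittig olefination with the semi-stabilised silylpropargyl ylide should form the C6=C7 alkene and bring in C4–C6 as a silyl-capped alkyne, and base-catalysed methanolysis of the C(sp)–Si bond in the same pot should unmask the terminal alkyne; the E/Z mixture is acceptable because the C6=C7 geometry is erased in step 4.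

Step 3
Reactants: 9 4-[3,4-bis(benzyloxy)phenyl]but-3-en-1-yne (E/Z mixture); 4 (2E)-3-[4-(benzyloxy)-3,5-dimethoxyphenyl]-N-methoxy-N-methylprop-2-enamide
Product: 12 (1E)-1-[4-(benzyloxy)-3,5-dimethoxyphenyl]-7-[3,4-bis(benzyloxy)phenyl]hepta-1,6-dien-4-yn-3-one (E/Z mixture at C6=C7), via lithium acetylide 10 (not isolated), via tetrahedral lithium adduct 11 (not isolated)
Conditions: n-BuLi, THF, −78 °C; then 4, −78 → 0 °C; inverse quench into cold 1 M aq. HCl
Reagents that add atoms: none
Why: n-BuLi removes the acetylenic proton of 9 to give the sp-carbanion 10, which adds 1,2 to the amide carbonyl of 4 to give the N-methoxy-chelated tetrahedral lithium adduct 11; this adduct survives until the acidic quench and only then collapses to the ketone, so a single acetylide is taken up. The closest known reaction type is the Weinreb ketone synthesis in its alkynyllithium variant with α,β-unsaturated Weinreb amides, which gives cross-conjugated enynones. The new bond is C3–C4 of the heptane chain, made between the acyl carbon of the syringyl half and the terminal alkyne carbon of the catechol half. No ring is closed and no stereocentre is created; the E geometry at C1=C2 is carried over from 4 and the geometry at C6=C7 is irrelevant. The selectivities needed are 1,2- over 1,4-addition, which the hard lithium acetylide and lithium coordination at the N-methoxy amide should secure, and mono-addition, which the chelate secures. Conjugate addition of the released N,O-dimethylhydroxylamine to the ynone should be suppressed by the cold inverse quench into aqueous acid, which protonates the amine as it is set free.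

Step 4
Reactants: 12 (1E)-1-[4-(benzyloxy)-3,5-dimethoxyphenyl]-7-[3,4-bis(benzyloxy)phenyl]hepta-1,6-dien-4-yn-3-one (E/Z mixture at C6=C7)
Product: 13 7-(3,4-dihydroxyphenyl)-1-(4-hydroxy-3,5-dimethoxyphenyl)heptan-3-one
Conditions: H2 (1 atm), 10% Pd/C, EtOAc–EtOH, rt; filtration and concentration under N2
Reagents that add atoms: none
Why: Heterogeneous catalytic hydrogenation over Pd/C should saturate the two styrenyl alkenes and the ynone triple bond and cleave the three benzyl aryl ethers by hydrogenolysis in one operation, while the non-benzylic dialkyl ketone at C3 and the aryl methyl ethers should not be reduced under these mild conditions.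

Compound list
1 | 4-(benzyloxy)-3,5-dimethoxybenzaldehyde | COc1cc(C=O)cc(OC)c1OCc1ccccc1 | starting material
2 | diethyl {2-[methoxy(methyl)amino]-2-oxoethyl}phosphonate | CCOP(=O)(CC(=O)N(C)OC)OCC | starting material
3 | sodium salt of the α-carbanion of 2 (not isolated) | CCOP(=O)([CH-]C(=O)N(C)OC)OCC.[Na+] | intermediate
4 | (2E)-3-[4-(benzyloxy)-3,5-dimethoxyphenyl]-N-methoxy-N-methylprop-2-enamide | COc1cc(/C=C/C(=O)N(C)OC)cc(OC)c1OCc1ccccc1 | intermediate
5 | 3,4-bis(benzyloxy)benzaldehyde | O=Cc1ccc(OCc2ccccc2)c(OCc2ccccc2)c1 | starting material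
6 | [3-(trimethylsilyl)prop-2-yn-1-yl]triphenylphosphonium bromide | C[Si](C)(C)C#CC[P+](c1ccccc1)(c1ccccc1)c1ccccc1.[Br-] | starting material
7 | triphenyl[3-(trimethylsilyl)prop-2-yn-1-ylidene]phosphorane, the ylide of 6 (not isolated) | C[Si](C)(C)C#CC=P(c1ccccc1)(c1ccccc1)c1ccccc1 | intermediate
8 | {4-[3,4-bis(benzyloxy)phenyl]but-3-en-1-yn-1-yl}trimethylsilane, E/Z mixture (not isolated) | C[Si](C)(C)C#CC=Cc1ccc(OCc2ccccc2)c(OCc2ccccc2)c1 | intermediate
9 | 4-[3,4-bis(benzyloxy)phenyl]but-3-en-1-yne, E/Z mixture | C#CC=Cc1ccc(OCc2ccccc2)c(OCc2ccccc2)c1 | intermediate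
10 | lithium acetylide of 9 (not isolated) | [Li]C#CC=Cc1ccc(OCc2ccccc2)c(OCc2ccccc2)c1 | intermediate
11 | lithium alkoxide of the tetrahedral N-methoxy-N-methyl hemiaminal formed from 10 and 4, racemic at the carbinol carbon (not isolated) | COc1cc(/C=C/C(O[Li])(C#CC=Cc2ccc(OCc3ccccc3)c(OCc3ccccc3)c2)N(C)OC)cc(OC)c1OCc1ccccc1 | intermediate
12 | (1E)-1-[4-(benzyloxy)-3,5-dimethoxyphenyl]-7-[3,4-bis(benzyloxy)phenyl]hepta-1,6-dien-4-yn-3-one, E/Z mixture at C6=C7 | COc1cc(/C=C/C(=O)C#CC=Cc2ccc(OCc3ccccc3)c(OCc3ccccc3)c2)cc(OC)c1OCc1ccccc1 | intermediate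
13 | 7-(3,4-dihydroxyphenyl)-1-(4-hydroxy-3,5-dimethoxyphenyl)heptan-3-one | COc1cc(CCC(=O)CCCCc2ccc(O)c(O)c2)cc(OC)c1O | target

Total step count: 4. Longest linear sequence: 3 steps (1 → 4 → 12 → 13, or 5 → 9 → 12 → 13).

Steps most likely to fail

Step 3. The acetylide may add slowly or partly in the 1,4 sense to the electron-rich cinnamoyl amide. The released N,O-dimethylhydroxylamine may add to the ynone during work-up. The lithium enynide may oligomerise on warming. The fallback replaces the stoichiometric lithium acetylide by a catalytic acyl Sonogashira coupling. It sets out from aldehyde 1: Knoevenagel–Doebner condensation with malonic acid (pyridine, cat. piperidine, 90 °C) should give (2E)-3-[4-(benzyloxy)-3,5-dimethoxyphenyl]prop-2-enoic acid F1. Oxalyl chloride with catalytic DMF in CH2Cl2 should convert it to (2E)-3-[4-(benzyloxy)-3,5-dimethoxyphenyl]prop-2-enoyl chloride F2. This chloride has no α-sp3 hydrogen and cannot form a ketene with amine base. It would be coupled with enyne 9 (PdCl2(PPh3)2, CuI, Et3N, THF, rt) and comes back to the route at compound 12.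

Step 2. The propargylic ylide may isomerise to its allenyl form or decompose before olefination, and the terminal enyne may polymerise during the in-pot desilylation and concentration. The fallback builds the alkyne by one-carbon homologation instead of carrying it in the olefination reagent. It sets out from aldehyde 5: Wittig reaction with (triphenylphosphoranylidene)acetaldehyde (toluene, 80 °C) should give (2E)-3-[3,4-bis(benzyloxy)phenyl]prop-2-enal F3. Corey–Fuchs dibromo-olefination (CBr4, PPh3, CH2Cl2, 0 °C) should give 4-[(1E)-4,4-dibromobuta-1,3-dien-1-yl]-1,2-bis(benzyloxy)benzene F4. Treatment with two equivalents of n-BuLi (THF, −78 °C) should give the lithium acetylide directly, so the fallback comes back to the route at compound 10 (as its E isomer), which is used in step 3 without isolation of 9.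

Step 4. The C3 carbonyl may be over-reduced while it is still conjugated (allylic or propargylic alcohol, then hydrogenolysis). Hydrogenolysis of the hindered benzyl ether between the two methoxy groups may stall. The free catechol may oxidise in air on work-up. The fallback separates saturation from deprotection and removes the benzyl groups without hydrogen. It sets out from compound 12: hydrogenation over Pd/C poisoned with diphenyl sulfide (H2, 1 atm, EtOAc, rt), which should spare benzyl ethers and ketones, would give 1-[4-(benzyloxy)-3,5-dimethoxyphenyl]-7-[3,4-bis(benzyloxy)phenyl]heptan-3-one F5. Lewis-acid debenzylation with BCl3 and pentamethylbenzene as cation scavenger (CH2Cl2, −78 °C) then comes back to the route at compound 13.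

Further compounds
F1 | step 3 | (2E)-3-[4-(benzyloxy)-3,5-dimethoxyphenyl]prop-2-enoic acid | COc1cc(/C=C/C(=O)O)cc(OC)c1OCc1ccccc1
F2 | step 3 | (2E)-3-[4-(benzyloxy)-3,5-dimethoxyphenyl]prop-2-enoyl chloride | COc1cc(/C=C/C(=O)Cl)cc(OC)c1OCc1ccccc1
F3 | step 2 | (2E)-3-[3,4-bis(benzyloxy)phenyl]prop-2-enal | O=C/C=C/c1ccc(OCc2ccccc2)c(OCc2ccccc2)c1
F4 | step 2 | 4-[(1E)-4,4-dibromobuta-1,3-dien-1-yl]-1,2-bis(benzyloxy)benzene | BrC(Br)=C/C=C/c1ccc(OCc2ccccc2)c(OCc2ccccc2)c1
F5 | step 4 | 1-[4-(benzyloxy)-3,5-dimethoxyphenyl]-7-[3,4-bis(benzyloxy)phenyl]heptan-3-one | COc1cc(CCC(=O)CCCCc2ccc(OCc3ccccc3)c(OCc3ccccc3)c2)cc(OC)c1OCc1ccccc1
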